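Ring A is numbered C1 (OMe), C2 (H), C3 (OH), C4 (H), C5 (CH2CH2 arm to ring B) and C6 (CH2 to ring C). The plan exploits its two complementary edges. The meta-dioxygenated C1–C4 edge maps onto an acetoacetate-derived ketene-acetal siloxydiene, and the neighbouring carbon-substituted atoms C5 and C6 map onto an alkyne. A single thermal [4+2] cycloaddition–aromatisation forms C1–C6 and C4–C5, closes ring A with all four substituents placed, and delivers C1–OMe and C3–OH already distinguished. The precursor is a linear ynone. Its 4-benzyloxybenzoyl group polarises the triple bond and is later deoxygenated to the C6 benzyl group, while the other alkyne carbon carries the 2-(2-benzyloxyphenyl)ethyl arm.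

Key step: step 5

Remark: the target has no stereocentre, stereogenic axis or stereogenic alkene, so it is achiral and no step needs stereocontrol; the three starting materials are taken as catalogue items.

Step 1
Reactants: 1 3,4-dihydrocoumarin
Product: 3 methyl 3-[2-(benzyloxy)phenyl]propanoate, via methyl 3-(2-hydroxyphenyl)propanoate 2 (not isolated)
Conditions: K2CO3, dry MeOH, rt; then BnBr, 50 °C
Reagents that add atoms: methanol, CO; benzyl bromide, BrCc1ccccc1
Why: Carbonate-mediated methanolysis (transesterification) of the aryl lactone frees the phenoxide of 2, which is trapped in the same flask by Williamson etherification, so relactonisation is blocked; no stereocentre is formed.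

Step 2
Reactants: 3 methyl 3-[2-(benzyloxy)phenyl]propanoate
Product: 5 1-(benzyloxy)-2-(but-3-yn-1-yl)benzene, via 3-[2-(benzyloxy)phenyl]propanal 4 (not isolated)
Conditions: DIBAL-H, CH2Cl2, −78 °C; then MeOH, K2CO3, Ohira–Bestmann reagent, −78 °C → rt; Rochelle salt work-up
Reagents that add atoms: dimethyl (1-diazo-2-oxopropyl)phosphonate, CC(=O)C(=[N+]=[N-])P(=O)(OC)OC
Why: Partial ester reduction halts at the aluminium hemiacetal at −78 °C, methanol releases aldehyde 4, and the Ohira–Bestmann variant of the Seyferth–Gilbert homologation converts it to the terminal alkyne in the same flask, a known one-pot ester-to-alkyne sequence that leaves aryl benzyl ethers untouched.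

Step 3
Reactants: 5 1-(benzyloxy)-2-(but-3-yn-1-yl)benzene; 6 4-(benzyloxy)benzoyl chloride
Product: 7 1-[4-(benzyloxy)phenyl]-5-[2-(benzyloxy)phenyl]pent-2-yn-1-one
Conditions: PdCl2(PPh3)2 (2 mol %), CuI (4 mol %), Et3N (1.2 equiv), degassed THF, rt
Reagents that add atoms: none
Why: The acyl Sonogashira coupling (Pd/Cu-catalysed acylation of a terminal alkyne by an aroyl chloride) gives the ynone directly at the ketone oxidation level, under conditions mild enough to avoid isomerising the propargylic CH2.

Step 4
Reactants: 8 4,4-dimethoxybut-3-en-2-one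
Product: 9 1,1-dimethoxy-3-(trimethylsilyloxy)buta-1,3-diene
Conditions: TMSCl, Et3N, ZnCl2 (cat.), PhMe, 40 °C; filtration under N2, distillation under reduced pressure
Reagents that add atoms: chlorotrimethylsilane, C[Si](C)(C)Cl
Why: This is soft enolisation with O-silylation, the standard silyl enol ether synthesis used to turn β-alkoxy enones into 2-siloxydienes, and the methyl group is the only enolisable position of 8, so only the cross-conjugated diene can form.

Step 5
Reactants: 7 1-[4-(benzyloxy)phenyl]-5-[2-(benzyloxy)phenyl]pent-2-yn-1-one; 9 1,1-dimethoxy-3-(trimethylsilyloxy)buta-1,3-diene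
Product: 12 {4-hydroxy-2-methoxy-6-[2-(2-benzyloxyphenyl)ethyl]phenyl}[4-(benzyloxy)phenyl]methanone, via cyclohexa-1,4-diene cycloadduct 10 (not isolated), via aryl trimethylsilyl ether 11 (not isolated)
Conditions: 9 (3 equiv, in portions), PhMe, 120 °C, sealed tube, base-washed glassware; then 1 M HCl, THF, rt
Reagents that add atoms: none
Why: This is a normal-electron-demand Diels–Alder reaction, concerted but strongly asynchronous, in which the CH2 terminus of 9 (future C4) bonds first to the β-alkyne carbon of 7 (C5) and the acetal carbon (C1) follows onto the α-carbon (C6) to give 10, which expels methanol across C1/C4 on heating to give 11, whose O–Si bond the dilute acid then cleaves. The closest known reaction type is the cycloaddition–aromatisation of 1,1-dialkoxy-3-siloxybuta-1,3-dienes with acetylenic esters and ketones, an established entry to resorcinol monoethers, applied here to an internal aryl ynone. Ring A, the only ring made, is closed in an intermolecular [4+2] mode from four diene carbons and two alkyne carbons, and irreversible aromatisation pulls the sequence forward. No stereocentre arises, because every ring atom ends sp2. Only regioselectivity is required, and matched polarity secures it: all three oxygen donors of 9 push electron density to its CH2 terminus, the aroyl group of 7 makes the arm-bearing alkyne carbon the electrophilic one, and even a fully stepwise Mukaiyama–Michael/ring-closure course would give the same connectivity. The two oxygens are differentiated by construction, since C1 keeps one methoxy group of the acetal whereas C3 carries only a labile silyl group.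

Step 6
Reactants: 12 {4-hydroxy-2-methoxy-6-[2-(2-benzyloxyphenyl)ethyl]phenyl}[4-(benzyloxy)phenyl]methanone
Product: 15 4-[4-(benzyloxy)benzyl]-3-{2-[2-(benzyloxy)phenyl]ethyl}-5-methoxyphenol, via racemic benzhydrol 13 (not isolated), via diarylmethyl cation 14 (not isolated)
Conditions: Et3SiH (5 equiv), TFA, CH2Cl2, 0 °C → rt
Reagents that add atoms: none
Why: In this Kursanov–Parnes ionic hydrogenation the protonated ketone takes hydride to give 13, which ionises at once to 14 (the O-protonated para-quinone methide of ring A, stabilised by C3–OH, C1–OMe and the ring C ether) and takes a second hydride, while excess silane should outrun Friedel–Crafts capture by ring B, whose free ortho position lies meta to its ether oxygen; the transient racemic carbinol centre is erased.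

Step 7
Reactants: 15 4-[4-(benzyloxy)benzyl]-3-{2-[2-(benzyloxy)phenyl]ethyl}-5-methoxyphenol
Product: 16 4-(4-hydroxybenzyl)-3-[2-(2-hydroxyphenyl)ethyl]-5-methoxyphenol (target CNP0289131.0)
Conditions: H2 (1 atm), 10% Pd/C, EtOAc–MeOH, rt
Reagents that add atoms: none
Why: Catalytic hydrogenolysis cleaves both aryl benzyl ethers under neutral conditions and should leave the methyl ether, the diarylmethane CH2 and the bibenzyl chain untouched.

Compound list
1 | 3,4-dihydrocoumarin (chroman-2-one) | O=C1CCc2ccccc2O1 | starting material
2 | methyl 3-(2-hydroxyphenyl)propanoate | COC(=O)CCc1ccccc1O | intermediate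
3 | methyl 3-[2-(benzyloxy)phenyl]propanoate | COC(=O)CCc1ccccc1OCc1ccccc1 | intermediate
4 | 3-[2-(benzyloxy)phenyl]propanal | O=CCCc1ccccc1OCc1ccccc1 | intermediate
5 | 1-(benzyloxy)-2-(but-3-yn-1-yl)benzene | C#CCCc1ccccc1OCc1ccccc1 | intermediate
6 | 4-(benzyloxy)benzoyl chloride | O=C(Cl)c1ccc(OCc2ccccc2)cc1 | starting material
7 | 1-[4-(benzyloxy)phenyl]-5-[2-(benzyloxy)phenyl]pent-2-yn-1-one | O=C(C#CCCc1ccccc1OCc1ccccc1)c1ccc(OCc2ccccc2)cc1 | intermediate
8 | 4,4-dimethoxybut-3-en-2-one | COC(OC)=CC(C)=O | starting material
9 | 1,1-dimethoxy-3-(trimethylsilyloxy)buta-1,3-diene | COC(OC)=CC(=C)O[Si](C)(C)C | intermediate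
10 | {2-{2-[2-(benzyloxy)phenyl]ethyl}-6,6-dimethoxy-4-[(trimethylsilyl)oxy]cyclohexa-1,4-dien-1-yl}[4-(benzyloxy)phenyl]methanone | COC1(OC)C=C(O[Si](C)(C)C)CC(CCc2ccccc2OCc2ccccc2)=C1C(=O)c1ccc(OCc2ccccc2)cc1 | intermediate
11 | {2-{2-[2-(benzyloxy)phenyl]ethyl}-6-methoxy-4-[(trimethylsilyl)oxy]phenyl}[4-(benzyloxy)phenyl]methanone | COc1cc(O[Si](C)(C)C)cc(CCc2ccccc2OCc2ccccc2)c1C(=O)c1ccc(OCc2ccccc2)cc1 | intermediate
12 | {4-hydroxy-2-methoxy-6-[2-(2-benzyloxyphenyl)ethyl]phenyl}[4-(benzyloxy)phenyl]methanone | COc1cc(O)cc(CCc2ccccc2OCc2ccccc2)c1C(=O)c1ccc(OCc2ccccc2)cc1 | intermediate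
13 | 4-{[4-(benzyloxy)phenyl](hydroxy)methyl}-3-{2-[2-(benzyloxy)phenyl]ethyl}-5-methoxyphenol (racemic; the centre is erased in the same step) | COc1cc(O)cc(CCc2ccccc2OCc2ccccc2)c1C(O)c1ccc(OCc2ccccc2)cc1 | intermediate
14 | [4-(benzyloxy)phenyl]{2-{2-[2-(benzyloxy)phenyl]ethyl}-4-hydroxy-6-methoxyphenyl}methylium (O-protonated ring A para-quinone methide) | COc1cc(O)cc(CCc2ccccc2OCc2ccccc2)c1[CH+]c1ccc(OCc2ccccc2)cc1 | intermediate
15 | 4-[4-(benzyloxy)benzyl]-3-{2-[2-(benzyloxy)phenyl]ethyl}-5-methoxyphenol | COc1cc(O)cc(CCc2ccccc2OCc2ccccc2)c1Cc1ccc(OCc2ccccc2)cc1 | intermediate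
16 | 4-(4-hydroxybenzyl)-3-[2-(2-hydroxyphenyl)ethyl]-5-methoxyphenol (achiral) | COc1cc(O)cc(CCc2ccccc2O)c1Cc1ccc(O)cc1 | target

Total step count: 7. Longest linear sequence: 6 steps (1 → 3 → 5 → 7 → 12 → 15 → 16). Step 4 is a one-step side branch.

Steps most likely to fail

Step 5 (key step). The internal triple bond, activated only by a donor-substituted aroyl group, may react more slowly than the ketene-acetal diene decays by hydrolysis, proton transfer or thermal silyl migration, so conversion may stall. The fallback sets out from 5 and comes back at 13. It changes the activating group from aroyl to formyl and attaches ring C only after ring A exists. Alkyne 5 is lithiated (n-BuLi, THF, −78 °C) and formylated with DMF to 5-[2-(benzyloxy)phenyl]pent-2-ynal F1. This smaller and more electrophilic dienophile should combine with 9 at 60–80 °C in toluene to give 2-{2-[2-(benzyloxy)phenyl]ethyl}-6,6-dimethoxy-4-[(trimethylsilyl)oxy]cyclohexa-1,4-diene-1-carbaldehyde F2. F2 loses methanol to give 2-{2-[2-(benzyloxy)phenyl]ethyl}-6-methoxy-4-[(trimethylsilyl)oxy]benzaldehyde F3, and acid work-up gives 2-{2-[2-(benzyloxy)phenyl]ethyl}-4-hydroxy-6-methoxybenzaldehyde F4. Excess commercial 4-(benzyloxy)phenylmagnesium bromide (the first equivalent is spent on the phenol) adds to the aldehyde to give benzhydrol 13, now isolated. Et3SiH/TFA then carries 13 on to 15 as in step 6.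

Step 6. Hydride transfer to the hindered, doubly donor-stabilised protonated ketone may be slow. Long acid exposure invites loss of benzyl groups with C-benzylation of ring A, or arylation of the cation. The fallback sets out from 12 and comes back at 16. The carbonyl is reduced under basic conditions and the C–O bond is cleaved on a metal surface instead of through an acid-generated cation. Excess LiAlH4 in refluxing THF should take 12 to benzhydrol 13, used crude. Any over-reduction through the phenoxide-derived quinone methide only yields 15, which converges in the next operation. Hydrogenation over Pd/C in EtOH containing a little AcOH then cleaves the doubly benzylic C–OH bond together with both benzyl ethers and arrives directly at 16.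

Step 2. Premature collapse of the aluminium hemiacetal may cause over-reduction to the alcohol, and aluminium salts may slow the homologation in the same flask. The fallback sets out from 3 and comes back at 4, and so at 5. Partial reduction is replaced by a full reduction and reoxidation. LiAlH4 in THF at 0 °C gives 3-[2-(benzyloxy)phenyl]propan-1-ol F5. Dess–Martin periodinane in CH2Cl2 oxidises it to aldehyde 4, now isolated and free of aluminium residues. Aldehyde 4 is then treated separately with the Ohira–Bestmann reagent and K2CO3 in MeOH to give 5.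

Further compounds
F1 | step 5 | 5-[2-(benzyloxy)phenyl]pent-2-ynal | O=CC#CCCc1ccccc1OCc1ccccc1
F2 | step 5 | 2-{2-[2-(benzyloxy)phenyl]ethyl}-6,6-dimethoxy-4-[(trimethylsilyl)oxy]cyclohexa-1,4-diene-1-carbaldehyde | COC1(OC)C=C(O[Si](C)(C)C)CC(CCc2ccccc2OCc2ccccc2)=C1C=O
F3 | step 5 | 2-{2-[2-(benzyloxy)phenyl]ethyl}-6-methoxy-4-[(trimethylsilyl)oxy]benzaldehyde | COc1cc(O[Si](C)(C)C)cc(CCc2ccccc2OCc2ccccc2)c1C=O
F4 | step 5 | 2-{2-[2-(benzyloxy)phenyl]ethyl}-4-hydroxy-6-methoxybenzaldehyde | COc1cc(O)cc(CCc2ccccc2OCc2ccccc2)c1C=O
F0 | step 6 | none | none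
F5 | step 2 | 3-[2-(benzyloxy)phenyl]propan-1-ol | OCCCc1ccccc1OCc1ccccc1
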